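**Retrosynthetic overview**

1. The C40 polyene is cut at C11=C12 and C11'=C12' into two C15 phosphonium salts (cyclohexene end 19, triol end 33) and the C10 dialdehyde 20, joined by two Wittig reactions.
2. The cyclohexene (ε) ring is made in one operation from the acyclic chiral acetal 7 and 2-methylpropene: Prins addition forms C2'–C3', cation–olefin closure forms C1'–C6', and loss of H-4' sets the C4'=C5' olefin, as in the ε-cyclisation of carotenoid biosynthesis.
3. Enabling feature: in this ring the quaternary C1' (gem-dimethyl) lies 1,3 to the C3' carbinol through C2'H2 (2-methylpropene added to an aldehyde carbon), and C3'–C4'–C5'(Me)=C6' is a homoallylic olefin placed to trap the C1' cation.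
4. C3' is set by the (2S,4S)-pentane-2,4-diol acetal template; C6' is relayed from it through a chair transition state with the (E)-olefin.
5. The trihydroxycyclohexane ring is bought as (4R,6R)-actinol 22; its 5,6-diol comes from an anti epoxide (Sharpless) opened by water at C5 with inversion. Only the cyclohexene ring is formed in the route (step 5).

Key step: step 5

Remark: carotenoid numbering is used (C1'–C6' for the cyclohexene ring, C1–C6 for the trihydroxycyclohexane ring); (4R,6R)-actinol 22 and the C10 dialdehyde 20 are taken as purchasable.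

**Route**

Step 1
Reactants: 1 4,4-dimethoxybutan-2-one; 2 triethyl phosphonoacetate
Product: 3 ethyl (2E)-5,5-dimethoxy-3-methylpent-2-enoate
Conditions: NaH, THF, 0 °C to rt; minor (2Z)-isomer removed by chromatography
Reagents that add atoms: none
Why: Horner–Wadsworth–Emmons olefination of the methyl ketone should give mainly the (E)-enoate, and the olefin geometry that later controls C6' is secured here by separation.

Step 2
Reactants: 3 ethyl (2E)-5,5-dimethoxy-3-methylpent-2-enoate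
Product: 4 (2E)-5,5-dimethoxy-3-methylpent-2-en-1-ol
Conditions: iBu2AlH, CH2Cl2, −78 °C
Reagents that add atoms: none
Why: 1,2-reduction of the enoate by the aluminium hydride should give the allylic alcohol without touching the acetal.

Step 3
Reactants: 4 (2E)-5,5-dimethoxy-3-methylpent-2-en-1-ol
Product: 5 (2E)-5,5-dimethoxy-3-methylpent-2-en-1-yl pivalate
Conditions: pivaloyl chloride, pyridine, 4-(dimethylamino)pyridine (cat.), CH2Cl2, 0 °C
Reagents that add atoms: pivaloyl chloride CC(C)(C)C(=O)Cl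
Why: Acylation of the primary alcohol gives a hindered ester that should resist Lewis-acid ionisation in step 5 and base in step 6.

Step 4
Reactants: 5 (2E)-5,5-dimethoxy-3-methylpent-2-en-1-yl pivalate; 6 (2S,4S)-pentane-2,4-diol
Product: 7 (2E)-4-[(4S,6S)-4,6-dimethyl-1,3-dioxan-2-yl]-3-methylbut-2-en-1-yl pivalate
Conditions: pyridinium p-toluenesulfonate (cat.), benzene, reflux with removal of methanol
Reagents that add atoms: none
Why: Acid-catalysed transacetalisation driven by loss of methanol should give the dioxane; the diol is C2-symmetric, so no new stereocentre arises.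

Step 5
Reactants: 7 (2E)-4-[(4S,6S)-4,6-dimethyl-1,3-dioxan-2-yl]-3-methylbut-2-en-1-yl pivalate; 8 2-methylpropene
Product: 9 [(1R,4R)-4-{[(2S,4S)-4-hydroxypentan-2-yl]oxy}-2,6,6-trimethylcyclohex-2-en-1-yl]methyl pivalate
Conditions: TiCl4 (2.2 equiv, slow addition), 2,6-di-tert-butyl-4-methylpyridine, 8 (2 equiv), CH2Cl2 (high dilution), −78 °C; aq. NaHCO3
Reagents that add atoms: none
Why: Proposed new method: TiCl4 ionises the acetal at the oxygen next to the axial methyl group, the CH2 terminus of 2-methylpropene attacks the acetal carbon anti to the departing oxygen (Prins addition, forming C2'–C3' and the C3' ether), and the tertiary cation formed at C1' is captured at C6' by the (E)-trisubstituted olefin before the C5' cation loses H-4' to the hindered pyridine. The closest known reaction types are the coupling of chiral 2,4-pentanediol acetals with π-nucleophiles, acetal-initiated cation–olefin cyclisation and the acid cyclisation of geranyl esters to α-cyclogeranyl esters; the sequence copies the biosynthetic ε-cyclisation, with the C1' cation made by C–C bond formation instead of protonation. The cyclohexene ring closes in a 6-endo-trig cation–olefin mode through a chair. C3' should come out R because the (4S,6S) template forces displacement with inversion on one face of the acetal carbon; C6' should come out R because the C3' ether and the CH2OPiv group of the (E)-olefin both sit equatorial in the chair, which gives the trans-3',6' relationship. The step needs capture of the oxocarbenium ion by the alkene and of the tertiary cation by the internal olefin faster than oligomerisation of 2-methylpropene, which the low alkene concentration and the unimolecular ring closure should secure, and it needs proton loss toward C4', the kinetic outcome known from the α-ionone and α-cyclogeranyl series. The hindered pivalate should keep the allylic C7' oxygen from ionising, and the pyridine base suppresses protic initiation.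

Step 6
Reactants: 9 [(1R,4R)-4-{[(2S,4S)-4-hydroxypentan-2-yl]oxy}-2,6,6-trimethylcyclohex-2-en-1-yl]methyl pivalate
Product: 11 [(1R,4R)-4-hydroxy-2,6,6-trimethylcyclohex-2-en-1-yl]methyl pivalate, via (2S)-4-oxopentan-2-yl ether 10 (not isolated)
Conditions: Dess–Martin periodinane, CH2Cl2, rt; then DBU (1,8-diazabicyclo[5.4.0]undec-7-ene), CH2Cl2, rt
Reagents that add atoms: none
Why: Dess–Martin oxidation of the auxiliary carbinol followed by base-induced β-elimination (E1cB, retro-oxa-Michael) should release the C3' alcohol without touching either ring stereocentre.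

Step 7
Reactants: 11 [(1R,4R)-4-hydroxy-2,6,6-trimethylcyclohex-2-en-1-yl]methyl pivalate
Product: 12 [(1R,4R)-4-(tert-butyldimethylsilyloxy)-2,6,6-trimethylcyclohex-2-en-1-yl]methyl pivalate
Conditions: tert-butyldimethylsilyl chloride, imidazole, DMF, rt
Reagents that add atoms: tert-butyldimethylsilyl chloride CC(C)(C)[Si](C)(C)Cl
Why: Silylation of the secondary allylic alcohol protects C3'–OH for the chain-building steps.

Step 8
Reactants: 12 [(1R,4R)-4-(tert-butyldimethylsilyloxy)-2,6,6-trimethylcyclohex-2-en-1-yl]methyl pivalate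
Product: 13 [(1R,4R)-4-(tert-butyldimethylsilyloxy)-2,6,6-trimethylcyclohex-2-en-1-yl]methanol
Conditions: iBu2AlH, CH2Cl2, −78 °C
Reagents that add atoms: none
Why: Reductive cleavage of the pivalate by the aluminium hydride should free the primary alcohol and leave the silyl ether intact.

Step 9
Reactants: 13 [(1R,4R)-4-(tert-butyldimethylsilyloxy)-2,6,6-trimethylcyclohex-2-en-1-yl]methanol
Product: 14 (1R,4R)-4-(tert-butyldimethylsilyloxy)-2,6,6-trimethylcyclohex-2-ene-1-carbaldehyde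
Conditions: Dess–Martin periodinane, pyridine, CH2Cl2, 0 °C
Reagents that add atoms: none
Why: Buffered Dess–Martin oxidation should give the β,γ-unsaturated aldehyde under conditions mild enough to avoid epimerisation at C6'.

Step 10
Reactants: 14 (1R,4R)-4-(tert-butyldimethylsilyloxy)-2,6,6-trimethylcyclohex-2-ene-1-carbaldehyde; 15 ethyl (2E)-4-(diethoxyphosphoryl)-3-methylbut-2-enoate
Product: 16 ethyl (2E,4E)-5-[(1R,4R)-4-(tert-butyldimethylsilyloxy)-2,6,6-trimethylcyclohex-2-en-1-yl]-3-methylpenta-2,4-dienoate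
Conditions: LiN(SiMe3)2, THF, −78 °C, then 14, −78 to 0 °C
Reagents that add atoms: none
Why: Horner–Wadsworth–Emmons olefination with the preformed C5 phosphonate anion should form the C7'=C8' bond E-selectively, with addition at low temperature expected to outrun enolisation.

Step 11
Reactants: 16 ethyl (2E,4E)-5-[(1R,4R)-4-(tert-butyldimethylsilyloxy)-2,6,6-trimethylcyclohex-2-en-1-yl]-3-methylpenta-2,4-dienoate
Product: 17 (2E,4E)-5-[(1R,4R)-4-(tert-butyldimethylsilyloxy)-2,6,6-trimethylcyclohex-2-en-1-yl]-3-methylpenta-2,4-dien-1-ol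
Conditions: iBu2AlH, CH2Cl2, −78 °C
Reagents that add atoms: none
Why: 1,2-reduction of the dienoate should give the C15 allylic alcohol.

Step 12
Reactants: 17 (2E,4E)-5-[(1R,4R)-4-(tert-butyldimethylsilyloxy)-2,6,6-trimethylcyclohex-2-en-1-yl]-3-methylpenta-2,4-dien-1-ol
Product: 19 [(2E,4E)-5-[(1R,4R)-4-(tert-butyldimethylsilyloxy)-2,6,6-trimethylcyclohex-2-en-1-yl]-3-methylpenta-2,4-dien-1-yl]triphenylphosphonium bromide, via allylic bromide 18 (not isolated)
Conditions: CBr4, PPh3, CH2Cl2, −20 °C; then PPh3, rt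
Reagents that add atoms: carbon tetrabromide BrC(Br)(Br)Br; triphenylphosphine c1ccc(cc1)P(c1ccccc1)c1ccccc1
Why: Appel bromination followed by quaternisation of triphenylphosphine should give the Wittig salt under neutral conditions that spare the allylic silyl ether.

Step 13
Reactants: 19 [(2E,4E)-5-[(1R,4R)-4-(tert-butyldimethylsilyloxy)-2,6,6-trimethylcyclohex-2-en-1-yl]-3-methylpenta-2,4-dien-1-yl]triphenylphosphonium bromide; 20 (2E,4E,6E)-2,7-dimethylocta-2,4,6-trienedial
Product: 21 (2E,4E,6E,8E,10E,12E)-13-[(1R,4R)-4-(tert-butyldimethylsilyloxy)-2,6,6-trimethylcyclohex-2-en-1-yl]-2,7,11-trimethyltrideca-2,4,6,8,10,12-hexaenal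
Conditions: NaOMe, MeOH/CH2Cl2, 0 °C to rt, 20 in threefold excess; then reflux in ethanol (Z to E isomerisation)
Reagents that add atoms: none
Why: Wittig olefination of the excess dialdehyde should stop at mono-condensation, and the new C11'=C12' bond is equilibrated thermally to E.

Step 14
Reactants: 22 (4R,6R)-4-hydroxy-2,2,6-trimethylcyclohexan-1-one
Product: 23 (4R,6R)-4-[tert-butyl(diphenyl)silyl]oxy-2,2,6-trimethylcyclohexan-1-one
Conditions: tert-butyl(chloro)diphenylsilane, imidazole, DMF, rt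
Reagents that add atoms: tert-butyl(chloro)diphenylsilane CC(C)(C)[Si](Cl)(c1ccccc1)c1ccccc1
Why: Silylation with the acid-stable diphenylsilyl group protects C3–OH through the acidic step 21.

Step 15
Reactants: 23 (4R,6R)-4-[tert-butyl(diphenyl)silyl]oxy-2,2,6-trimethylcyclohexan-1-one
Product: 24 (4R)-4-[tert-butyl(diphenyl)silyl]oxy-2,6,6-trimethylcyclohex-1-en-1-yl trifluoromethanesulfonate
Conditions: LiN(iPr)2, THF, −78 °C; then N-phenylbis(trifluoromethanesulfonimide), −78 °C to rt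
Reagents that add atoms: N-phenylbis(trifluoromethanesulfonimide) O=S(=O)(N(c1ccccc1)S(=O)(=O)C(F)(F)F)C(F)(F)F
Why: Enolate O-triflation can only go toward C5 because C1 is quaternary, so a single enol triflate should form.

Step 16
Reactants: 24 (4R)-4-[tert-butyl(diphenyl)silyl]oxy-2,6,6-trimethylcyclohex-1-en-1-yl trifluoromethanesulfonate
Product: 25 methyl (4R)-4-[tert-butyl(diphenyl)silyl]oxy-2,6,6-trimethylcyclohex-1-ene-1-carboxylate
Conditions: Pd(OAc)2 (cat.), PPh3, CO (1 atm), MeOH, Et3N, DMF, 60 °C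
Reagents that add atoms: carbon monoxide [C-]#[O+]; methanol CO
Why: Palladium-catalysed methoxycarbonylation of the enol triflate (oxidative addition to zerovalent palladium formed in situ, CO insertion, methanolysis) installs C7.

Step 17
Reactants: 25 methyl (4R)-4-[tert-butyl(diphenyl)silyl]oxy-2,6,6-trimethylcyclohex-1-ene-1-carboxylate
Product: 26 [(4R)-4-[tert-butyl(diphenyl)silyl]oxy-2,6,6-trimethylcyclohex-1-en-1-yl]methanol
Conditions: iBu2AlH, CH2Cl2, −78 °C
Reagents that add atoms: none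
Why: 1,2-reduction of the unsaturated ester should give the allylic alcohol needed for directed epoxidation.

Step 18
Reactants: 26 [(4R)-4-[tert-butyl(diphenyl)silyl]oxy-2,6,6-trimethylcyclohex-1-en-1-yl]methanol
Product: 27 [(1R,4S,6R)-4-[tert-butyl(diphenyl)silyl]oxy-2,2,6-trimethyl-7-oxabicyclo[4.1.0]heptan-1-yl]methanol
Conditions: Ti(OiPr)4, D-(−)-diethyl tartrate, tert-butyl hydroperoxide, 4 Å molecular sieves, CH2Cl2, −20 °C
Reagents that add atoms: tert-butyl hydroperoxide CC(C)(C)OO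
Why: Sharpless asymmetric epoxidation with the tartrate enantiomer that delivers oxygen to the face anti to the silyloxy group (the sterically matched case) should set C5 and C6 of the epoxide.

Step 19
Reactants: 27 [(1R,4S,6R)-4-[tert-butyl(diphenyl)silyl]oxy-2,2,6-trimethyl-7-oxabicyclo[4.1.0]heptan-1-yl]methanol
Product: 28 (1S,4S,6R)-4-[tert-butyl(diphenyl)silyl]oxy-2,2,6-trimethyl-7-oxabicyclo[4.1.0]heptane-1-carbaldehyde
Conditions: Dess–Martin periodinane, pyridine, CH2Cl2, 0 °C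
Reagents that add atoms: none
Why: Dess–Martin oxidation should give the epoxy aldehyde, which has no α-hydrogen and cannot epimerise.

Step 20
Reactants: 28 (1S,4S,6R)-4-[tert-butyl(diphenyl)silyl]oxy-2,2,6-trimethyl-7-oxabicyclo[4.1.0]heptane-1-carbaldehyde; 15 ethyl (2E)-4-(diethoxyphosphoryl)-3-methylbut-2-enoate
Product: 29 ethyl (2E,4E)-5-[(1S,4S,6R)-4-[tert-butyl(diphenyl)silyl]oxy-2,2,6-trimethyl-7-oxabicyclo[4.1.0]heptan-1-yl]-3-methylpenta-2,4-dienoate
Conditions: LiN(SiMe3)2, THF, −78 to 0 °C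
Reagents that add atoms: none
Why: Horner–Wadsworth–Emmons olefination should form the C7=C8 bond E-selectively and give the C15 epoxy dienoate.

Step 21
Reactants: 29 ethyl (2E,4E)-5-[(1S,4S,6R)-4-[tert-butyl(diphenyl)silyl]oxy-2,2,6-trimethyl-7-oxabicyclo[4.1.0]heptan-1-yl]-3-methylpenta-2,4-dienoate
Product: 30 ethyl (2E,4E)-5-[(1S,2S,4S)-4-[tert-butyl(diphenyl)silyl]oxy-1,2-dihydroxy-2,6,6-trimethylcyclohexyl]-3-methylpenta-2,4-dienoate
Conditions: HClO4 (cat., 0.05 M), THF/H2O 4:1, 0 °C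
Reagents that add atoms: water O
Why: Acid-catalysed epoxide hydrolysis should place water at C5 with inversion (C5 becomes S, C6–O is retained), because positive charge at C6 is disfavoured by the electron-poor dienoate and by the neopentyl environment.

Step 22
Reactants: 30 ethyl (2E,4E)-5-[(1S,2S,4S)-4-[tert-butyl(diphenyl)silyl]oxy-1,2-dihydroxy-2,6,6-trimethylcyclohexyl]-3-methylpenta-2,4-dienoate
Product: 31 (2E,4E)-5-[(1S,2S,4S)-4-[tert-butyl(diphenyl)silyl]oxy-1,2-dihydroxy-2,6,6-trimethylcyclohexyl]-3-methylpenta-2,4-dien-1-ol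
Conditions: iBu2AlH (excess), CH2Cl2, −78 °C
Reagents that add atoms: none
Why: 1,2-reduction of the dienoate should give the primary allylic alcohol, with the two tertiary hydroxyls only consuming hydride as alkoxides.

Step 23
Reactants: 31 (2E,4E)-5-[(1S,2S,4S)-4-[tert-butyl(diphenyl)silyl]oxy-1,2-dihydroxy-2,6,6-trimethylcyclohexyl]-3-methylpenta-2,4-dien-1-ol
Product: 33 [(2E,4E)-5-[(1S,2S,4S)-4-[tert-butyl(diphenyl)silyl]oxy-1,2-dihydroxy-2,6,6-trimethylcyclohexyl]-3-methylpenta-2,4-dien-1-yl]triphenylphosphonium bromide, via allylic bromide 32 (not isolated)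
Conditions: CBr4, PPh3, CH2Cl2, −20 °C; then PPh3, rt
Reagents that add atoms: carbon tetrabromide BrC(Br)(Br)Br; triphenylphosphine c1ccc(cc1)P(c1ccccc1)c1ccccc1
Why: Appel bromination should select the primary allylic hydroxyl over the hindered tertiary ones, and quaternisation then gives the Wittig salt without acid.

Step 24
Reactants: 33 [(2E,4E)-5-[(1S,2S,4S)-4-[tert-butyl(diphenyl)silyl]oxy-1,2-dihydroxy-2,6,6-trimethylcyclohexyl]-3-methylpenta-2,4-dien-1-yl]triphenylphosphonium bromide; 21 (2E,4E,6E,8E,10E,12E)-13-[(1R,4R)-4-(tert-butyldimethylsilyloxy)-2,6,6-trimethylcyclohex-2-en-1-yl]-2,7,11-trimethyltrideca-2,4,6,8,10,12-hexaenal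
Product: 34 (3S,5S,6S,3'R,6'R)-3-[tert-butyl(diphenyl)silyl]oxy-3'-(tert-butyldimethylsilyloxy)-5,6-dihydro-β,ε-carotene-5,6-diol
Conditions: NaOMe (excess), MeOH/CH2Cl2, rt, dark; then reflux in ethanol (Z to E isomerisation)
Reagents that add atoms: none
Why: Wittig olefination joins C11 to C12 and completes the C40 chain; the free tertiary hydroxyls are tolerated as alkoxides and the new double bond is equilibrated thermally to E.

Step 25
Reactants: 34 (3S,5S,6S,3'R,6'R)-3-[tert-butyl(diphenyl)silyl]oxy-3'-(tert-butyldimethylsilyloxy)-5,6-dihydro-β,ε-carotene-5,6-diol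
Product: 35 (3S,5S,6S,3'R,6'R)-5,6-dihydro-β,ε-carotene-3,5,6,3'-tetrol
Conditions: Bu4NF, THF, 0 °C to rt, dark, argon
Reagents that add atoms: none
Why: Fluoride-mediated desilylation should remove both silyl ethers under non-acidic conditions that spare the allylic alcohols and the polyene.

**Compound list**

1 | 4,4-dimethoxybutan-2-one | CC(=O)CC(OC)OC | starting material
2 | triethyl phosphonoacetate | CCOC(=O)CP(=O)(OCC)OCC | starting material
3 | ethyl (2E)-5,5-dimethoxy-3-methylpent-2-enoate | CCOC(=O)/C=C(C)/CC(OC)OC | intermediate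
4 | (2E)-5,5-dimethoxy-3-methylpent-2-en-1-ol | OC/C=C(C)/CC(OC)OC | intermediate
5 | (2E)-5,5-dimethoxy-3-methylpent-2-en-1-yl pivalate | CC(C)(C)C(=O)OC/C=C(C)/CC(OC)OC | intermediate
6 | (2S,4S)-pentane-2,4-diol | C[C@H](O)C[C@H](C)O | starting material
7 | (2E)-4-[(4S,6S)-4,6-dimethyl-1,3-dioxan-2-yl]-3-methylbut-2-en-1-yl pivalate | C[C@H]1C[C@H](C)OC(C/C(C)=C/COC(=O)C(C)(C)C)O1 | intermediate
8 | 2-methylpropene | CC(C)=C | starting material
9 | [(1R,4R)-4-{[(2S,4S)-4-hydroxypentan-2-yl]oxy}-2,6,6-trimethylcyclohex-2-en-1-yl]methyl pivalate | CC1=C[C@H](O[C@@H](C)C[C@H](C)O)CC(C)(C)[C@H]1COC(=O)C(C)(C)C | intermediate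
10 | [(1R,4R)-2,6,6-trimethyl-4-{[(2S)-4-oxopentan-2-yl]oxy}cyclohex-2-en-1-yl]methyl pivalate | CC1=C[C@H](O[C@@H](C)CC(C)=O)CC(C)(C)[C@H]1COC(=O)C(C)(C)C | intermediate
11 | [(1R,4R)-4-hydroxy-2,6,6-trimethylcyclohex-2-en-1-yl]methyl pivalate | CC1=C[C@H](O)CC(C)(C)[C@H]1COC(=O)C(C)(C)C | intermediate
12 | [(1R,4R)-4-(tert-butyldimethylsilyloxy)-2,6,6-trimethylcyclohex-2-en-1-yl]methyl pivalate | CC1=C[C@H](O[Si](C)(C)C(C)(C)C)CC(C)(C)[C@H]1COC(=O)C(C)(C)C | intermediate
13 | [(1R,4R)-4-(tert-butyldimethylsilyloxy)-2,6,6-trimethylcyclohex-2-en-1-yl]methanol | CC1=C[C@H](O[Si](C)(C)C(C)(C)C)CC(C)(C)[C@H]1CO | intermediate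
14 | (1R,4R)-4-(tert-butyldimethylsilyloxy)-2,6,6-trimethylcyclohex-2-ene-1-carbaldehyde | CC1=C[C@H](O[Si](C)(C)C(C)(C)C)CC(C)(C)[C@H]1C=O | intermediate
15 | ethyl (2E)-4-(diethoxyphosphoryl)-3-methylbut-2-enoate | CCOC(=O)/C=C(C)/CP(=O)(OCC)OCC | starting material
16 | ethyl (2E,4E)-5-[(1R,4R)-4-(tert-butyldimethylsilyloxy)-2,6,6-trimethylcyclohex-2-en-1-yl]-3-methylpenta-2,4-dienoate | CC1=C[C@H](O[Si](C)(C)C(C)(C)C)CC(C)(C)[C@H]1/C=C/C(C)=C/C(=O)OCC | intermediate
17 | (2E,4E)-5-[(1R,4R)-4-(tert-butyldimethylsilyloxy)-2,6,6-trimethylcyclohex-2-en-1-yl]-3-methylpenta-2,4-dien-1-ol | CC1=C[C@H](O[Si](C)(C)C(C)(C)C)CC(C)(C)[C@H]1/C=C/C(C)=C/CO | intermediate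
18 | {[(1R,4R)-4-[(1E,3E)-5-bromo-3-methylpenta-1,3-dien-1-yl]-3,5,5-trimethylcyclohex-2-en-1-yl]oxy}(tert-butyl)dimethylsilane | CC1=C[C@H](O[Si](C)(C)C(C)(C)C)CC(C)(C)[C@H]1/C=C/C(C)=C/CBr | intermediate
19 | [(2E,4E)-5-[(1R,4R)-4-(tert-butyldimethylsilyloxy)-2,6,6-trimethylcyclohex-2-en-1-yl]-3-methylpenta-2,4-dien-1-yl]triphenylphosphonium bromide | CC1=C[C@H](O[Si](C)(C)C(C)(C)C)CC(C)(C)[C@H]1/C=C/C(C)=C/C[P+](c1ccccc1)(c1ccccc1)c1ccccc1.[Br-] | intermediate
20 | (2E,4E,6E)-2,7-dimethylocta-2,4,6-trienedial | O=C/C(C)=C/C=C/C=C(C)/C=O | starting material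
21 | (2E,4E,6E,8E,10E,12E)-13-[(1R,4R)-4-(tert-butyldimethylsilyloxy)-2,6,6-trimethylcyclohex-2-en-1-yl]-2,7,11-trimethyltrideca-2,4,6,8,10,12-hexaenal | CC1=C[C@H](O[Si](C)(C)C(C)(C)C)CC(C)(C)[C@H]1/C=C/C(C)=C/C=C/C(C)=C/C=C/C=C(C)/C=O | intermediate
22 | (4R,6R)-4-hydroxy-2,2,6-trimethylcyclohexan-1-one | C[C@@H]1C[C@@H](O)CC(C)(C)C1=O | starting material
23 | (4R,6R)-4-[tert-butyl(diphenyl)silyl]oxy-2,2,6-trimethylcyclohexan-1-one | C[C@@H]1C[C@@H](O[Si](c2ccccc2)(c2ccccc2)C(C)(C)C)CC(C)(C)C1=O | intermediate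
24 | (4R)-4-[tert-butyl(diphenyl)silyl]oxy-2,6,6-trimethylcyclohex-1-en-1-yl trifluoromethanesulfonate | FC(F)(F)S(=O)(=O)OC1=C(C)C[C@@H](O[Si](c2ccccc2)(c2ccccc2)C(C)(C)C)CC1(C)C | intermediate
25 | methyl (4R)-4-[tert-butyl(diphenyl)silyl]oxy-2,6,6-trimethylcyclohex-1-ene-1-carboxylate | COC(=O)C1=C(C)C[C@@H](O[Si](c2ccccc2)(c2ccccc2)C(C)(C)C)CC1(C)C | intermediate
26 | [(4R)-4-[tert-butyl(diphenyl)silyl]oxy-2,6,6-trimethylcyclohex-1-en-1-yl]methanol | OCC1=C(C)C[C@@H](O[Si](c2ccccc2)(c2ccccc2)C(C)(C)C)CC1(C)C | intermediate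
27 | [(1R,4S,6R)-4-[tert-butyl(diphenyl)silyl]oxy-2,2,6-trimethyl-7-oxabicyclo[4.1.0]heptan-1-yl]methanol | OC[C@@]12O[C@]1(C)C[C@@H](O[Si](c3ccccc3)(c3ccccc3)C(C)(C)C)CC2(C)C | intermediate
28 | (1S,4S,6R)-4-[tert-butyl(diphenyl)silyl]oxy-2,2,6-trimethyl-7-oxabicyclo[4.1.0]heptane-1-carbaldehyde | O=C[C@@]12O[C@]1(C)C[C@@H](O[Si](c3ccccc3)(c3ccccc3)C(C)(C)C)CC2(C)C | intermediate
29 | ethyl (2E,4E)-5-[(1S,4S,6R)-4-[tert-butyl(diphenyl)silyl]oxy-2,2,6-trimethyl-7-oxabicyclo[4.1.0]heptan-1-yl]-3-methylpenta-2,4-dienoate | CCOC(=O)/C=C(C)/C=C/[C@@]12O[C@]1(C)C[C@@H](O[Si](c3ccccc3)(c3ccccc3)C(C)(C)C)CC2(C)C | intermediate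
30 | ethyl (2E,4E)-5-[(1S,2S,4S)-4-[tert-butyl(diphenyl)silyl]oxy-1,2-dihydroxy-2,6,6-trimethylcyclohexyl]-3-methylpenta-2,4-dienoate | CCOC(=O)/C=C(C)/C=C/[C@]1(O)C(C)(C)C[C@H](O[Si](c2ccccc2)(c2ccccc2)C(C)(C)C)C[C@]1(C)O | intermediate
31 | (2E,4E)-5-[(1S,2S,4S)-4-[tert-butyl(diphenyl)silyl]oxy-1,2-dihydroxy-2,6,6-trimethylcyclohexyl]-3-methylpenta-2,4-dien-1-ol | OC/C=C(C)/C=C/[C@]1(O)C(C)(C)C[C@H](O[Si](c2ccccc2)(c2ccccc2)C(C)(C)C)C[C@]1(C)O | intermediate
32 | (1S,2S,4S)-1-[(1E,3E)-5-bromo-3-methylpenta-1,3-dien-1-yl]-4-[tert-butyl(diphenyl)silyl]oxy-2,6,6-trimethylcyclohexane-1,2-diol | BrC/C=C(C)/C=C/[C@]1(O)C(C)(C)C[C@H](O[Si](c2ccccc2)(c2ccccc2)C(C)(C)C)C[C@]1(C)O | intermediate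
33 | [(2E,4E)-5-[(1S,2S,4S)-4-[tert-butyl(diphenyl)silyl]oxy-1,2-dihydroxy-2,6,6-trimethylcyclohexyl]-3-methylpenta-2,4-dien-1-yl]triphenylphosphonium bromide | [Br-].c1ccccc1[P+](c1ccccc1)(c1ccccc1)C/C=C(C)/C=C/[C@]1(O)C(C)(C)C[C@H](O[Si](c2ccccc2)(c2ccccc2)C(C)(C)C)C[C@]1(C)O | intermediate
34 | (3S,5S,6S,3'R,6'R)-3-[tert-butyl(diphenyl)silyl]oxy-3'-(tert-butyldimethylsilyloxy)-5,6-dihydro-β,ε-carotene-5,6-diol | CC1=C[C@H](O[Si](C)(C)C(C)(C)C)CC(C)(C)[C@H]1/C=C/C(C)=C/C=C/C(C)=C/C=C/C=C(C)/C=C/C=C(C)/C=C/[C@]1(O)C(C)(C)C[C@H](O[Si](c2ccccc2)(c2ccccc2)C(C)(C)C)C[C@]1(C)O | intermediate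
35 | (3S,5S,6S,3'R,6'R)-5,6-dihydro-β,ε-carotene-3,5,6,3'-tetrol | CC1=C[C@H](O)CC(C)(C)[C@H]1/C=C/C(C)=C/C=C/C(C)=C/C=C/C=C(C)/C=C/C=C(C)/C=C/[C@]1(O)C(C)(C)C[C@H](O)C[C@]1(C)O | target

**Step count**

Total steps: 25. Longest linear sequence: 15 steps (steps 1–13, then 24 and 25).

**Steps most likely to fail**

Step 5 (Proposed new method). The tertiary cation may add further 2-methylpropene (oligomerisation) or lose a proton before ring closure, and proton loss from the C5' cation may go toward the exocyclic or the C6' position. The fallback makes the two bonds in two separate, known operations. It sets out from 7: TiCl4-mediated addition of trimethyl(2-methylallyl)silane to the chiral acetal (allylsilane opening with inversion, −78 °C) should give (2E,5R)-5-{[(2S,4S)-4-hydroxypentan-2-yl]oxy}-3,7-dimethylocta-2,7-dien-1-yl pivalate F1. Proton-initiated cation–olefin cyclisation of this 1,5-diene (methanesulfonic acid, 2-nitropropane, −40 °C, the conditions class used for geranyl esters) then closes C1'–C6' through the same chair and returns to the route at 9.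

Step 21. Water may open the epoxide at C6 instead of C5, the C5 cation may undergo a 1,2-shift with ring contraction, or C6–O ionisation may lead to furanoid rearrangement. The fallback moves the opening to the epoxy alcohol stage, where chelation directs the nucleophile. It sets out from 27: Ti(OiPr)4-mediated opening with benzoic acid at the epoxide carbon remote from the carbinol (ring C5, inversion) should give (1S,2R,5S)-5-[tert-butyl(diphenyl)silyl]oxy-2-hydroxy-2-(hydroxymethyl)-1,3,3-trimethylcyclohexyl benzoate F2. Oxidation of the primary alcohol (SO3·pyridine, DMSO, Et3N) gives (1S,2S,5S)-5-[tert-butyl(diphenyl)silyl]oxy-2-formyl-2-hydroxy-1,3,3-trimethylcyclohexyl benzoate F3. Horner–Wadsworth–Emmons olefination with 15 (LiN(SiMe3)2, THF) gives ethyl (2E,4E)-5-[(1S,2S,4S)-2-(benzoyloxy)-4-[tert-butyl(diphenyl)silyl]oxy-1-hydroxy-2,6,6-trimethylcyclohexyl]-3-methylpenta-2,4-dienoate F4. iBu2AlH then cleaves the benzoate and reduces the ester in one operation, coming back to the route at 31.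

Step 10. The basic phosphonate anion may epimerise C6' or move the ring double bond into conjugation with the aldehyde, and addition to the hindered aldehyde may be slow. The fallback reverses the polarity so that no enolisable aldehyde is exposed to base. It sets out from 13: Mitsunobu thioetherification (1-phenyl-1H-tetrazole-5-thiol, PPh3, diisopropyl azodicarboxylate) should give 5-({[(1R,4R)-4-(tert-butyldimethylsilyloxy)-2,6,6-trimethylcyclohex-2-en-1-yl]methyl}sulfanyl)-1-phenyl-1H-tetrazole F5. Oxidation (H2O2, (NH4)6Mo7O24 cat., ethanol) gives 5-({[(1R,4R)-4-(tert-butyldimethylsilyloxy)-2,6,6-trimethylcyclohex-2-en-1-yl]methyl}sulfonyl)-1-phenyl-1H-tetrazole F6. Julia–Kocienski olefination of F6 with ethyl (2E)-3-methyl-4-oxobut-2-enoate (KN(SiMe3)2, THF, −78 °C) forms C7'=C8' and comes back to the route at 16.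

**Further compounds**

F1 | step 5 | (2E,5R)-5-{[(2S,4S)-4-hydroxypentan-2-yl]oxy}-3,7-dimethylocta-2,7-dien-1-yl pivalate | CC(=C)C[C@@H](O[C@@H](C)C[C@H](C)O)C/C(C)=C/COC(=O)C(C)(C)C
F2 | step 21 | (1S,2R,5S)-5-[tert-butyl(diphenyl)silyl]oxy-2-hydroxy-2-(hydroxymethyl)-1,3,3-trimethylcyclohexyl benzoate | OC[C@]1(O)C(C)(C)C[C@H](O[Si](c2ccccc2)(c2ccccc2)C(C)(C)C)C[C@]1(C)OC(=O)c1ccccc1
F3 | step 21 | (1S,2S,5S)-5-[tert-butyl(diphenyl)silyl]oxy-2-formyl-2-hydroxy-1,3,3-trimethylcyclohexyl benzoate | O=C[C@]1(O)C(C)(C)C[C@H](O[Si](c2ccccc2)(c2ccccc2)C(C)(C)C)C[C@]1(C)OC(=O)c1ccccc1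
F4 | step 21 | ethyl (2E,4E)-5-[(1S,2S,4S)-2-(benzoyloxy)-4-[tert-butyl(diphenyl)silyl]oxy-1-hydroxy-2,6,6-trimethylcyclohexyl]-3-methylpenta-2,4-dienoate | CCOC(=O)/C=C(C)/C=C/[C@]1(O)C(C)(C)C[C@H](O[Si](c2ccccc2)(c2ccccc2)C(C)(C)C)C[C@]1(C)OC(=O)c1ccccc1
F5 | step 10 | 5-({[(1R,4R)-4-(tert-butyldimethylsilyloxy)-2,6,6-trimethylcyclohex-2-en-1-yl]methyl}sulfanyl)-1-phenyl-1H-tetrazole | CC1=C[C@H](O[Si](C)(C)C(C)(C)C)CC(C)(C)[C@H]1CSc1nnnn1-c1ccccc1
F6 | step 10 | 5-({[(1R,4R)-4-(tert-butyldimethylsilyloxy)-2,6,6-trimethylcyclohex-2-en-1-yl]methyl}sulfonyl)-1-phenyl-1H-tetrazole | CC1=C[C@H](O[Si](C)(C)C(C)(C)C)CC(C)(C)[C@H]1CS(=O)(=O)c1nnnn1-c1ccccc1
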